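The route rests on disconnecting ring A, a hexasubstituted phloroglucinol, across C7–C8 and C4a–C8a. A thermal Danheiser benzannulation joins a 3-ethoxy-4-(arylmethyl)cyclobutenone carrying the four-ring phenolic chain (as benzyl ethers) to a triisopropylsiloxyalkyne carrying the salicyl group. In one operation it builds ring A with its three oxygens already differentiated (C7–OH, C8a–OSi, C5–OEt), places the chain benzyl at C6 and the salicyl benzyl at C8, and leaves C4a as the only free carbon, the site later used to build ring C. The chromone formed from it receives the phenyl group at C2 by enantioselective conjugate addition.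

Key step: step 12

Remarks
- Ring A atoms carry flavanone numbers (O1, C2–C4, C4a, C5–C8, C8a) from step 12 on.
- Bn = benzyl. ArT = the tetra-O-benzyl four-ring chain aryl group 2-(benzyloxy)-5-{2-(benzyloxy)-5-[2-(benzyloxy)-5-(2-(benzyloxy)benzyl)benzyl]benzyl}phenyl.
- All spectator phenols are carried as benzyl ethers, which tolerate the acidic steps 2, 4, 6, 9 and 15 and fall together with the C5 ethyl ether in step 18.
- Assumption: 1, 2 and 19 are bought as the O-benzyl compounds (each is otherwise one routine O-benzylation or bromination from 2-bromophenol, 3-bromo-4-hydroxybenzaldehyde or 2-(benzyloxy)benzyl alcohol).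

Step 1
Reactants: 1 1-(benzyloxy)-2-bromobenzene; 2 4-(benzyloxy)-3-bromobenzaldehyde
Product: 4 [2-(benzyloxy)phenyl][4-(benzyloxy)-3-bromophenyl]methanol (racemic), via aryllithium 3 (not isolated)
Conditions: n-BuLi, THF, –78 °C; then 2, –78 → –20 °C; aq NH4Cl
Reagents that add atoms: none
Why: Bromine–lithium exchange on 1 is fast at –78 °C and the aryllithium undergoes 1,2-addition to the aldehyde faster than it exchanges with the aryl bromide of 2, the racemic carbinol centre being removed in step 2.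

Step 2
Reactants: 4 [2-(benzyloxy)phenyl][4-(benzyloxy)-3-bromophenyl]methanol
Product: 5 1-(benzyloxy)-2-bromo-4-[2-(benzyloxy)benzyl]benzene
Conditions: Et3SiH, CF3CO2H, CH2Cl2, 0 °C
Reagents that add atoms: none
Why: Ionic hydrogenation, in which the doubly benzylic carbinol ionises to a cation stabilised by the para- and ortho-benzyloxy groups and is reduced by the silane, under conditions that spare aryl bromide and benzyl ethers.

Step 3
Reactants: 5 1-(benzyloxy)-2-bromo-4-[2-(benzyloxy)benzyl]benzene; 2 4-(benzyloxy)-3-bromobenzaldehyde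
Product: 7 [4-(benzyloxy)-3-bromophenyl]{2-(benzyloxy)-5-[2-(benzyloxy)benzyl]phenyl}methanol (racemic), via aryllithium 6 (not isolated)
Conditions: n-BuLi, THF, –78 °C; then 2, –78 → –20 °C; aq NH4Cl
Reagents that add atoms: none
Why: The same bromine–lithium exchange and aldehyde addition as in step 1, the exchange being far faster at –78 °C than deprotonation of the diarylmethane CH2 group.

Step 4
Reactants: 7 [4-(benzyloxy)-3-bromophenyl]{2-(benzyloxy)-5-[2-(benzyloxy)benzyl]phenyl}methanol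
Product: 8 1-(benzyloxy)-4-{2-(benzyloxy)-5-[2-(benzyloxy)benzyl]benzyl}-2-bromobenzene
Conditions: Et3SiH, CF3CO2H, CH2Cl2, 0 °C
Reagents that add atoms: none
Why: Ionic hydrogenation of an alkoxy-stabilised benzhydryl cation as in step 2.

Step 5
Reactants: 8 1-(benzyloxy)-4-{2-(benzyloxy)-5-[2-(benzyloxy)benzyl]benzyl}-2-bromobenzene; 2 4-(benzyloxy)-3-bromobenzaldehyde
Product: 10 [4-(benzyloxy)-3-bromophenyl](2-(benzyloxy)-5-{2-(benzyloxy)-5-[2-(benzyloxy)benzyl]benzyl}phenyl)methanol (racemic), via aryllithium 9 (not isolated)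
Conditions: n-BuLi, THF, –78 °C; then 2, –78 → –20 °C; aq NH4Cl
Reagents that add atoms: none
Why: Third cycle of bromine–lithium exchange and 1,2-addition to the aldehyde, identical in type to steps 1 and 3.

Step 6
Reactants: 10 [4-(benzyloxy)-3-bromophenyl](2-(benzyloxy)-5-{2-(benzyloxy)-5-[2-(benzyloxy)benzyl]benzyl}phenyl)methanol
Product: 11 ArT–Br, 1-(benzyloxy)-2-bromo-4-{2-(benzyloxy)-5-[2-(benzyloxy)-5-(2-(benzyloxy)benzyl)benzyl]benzyl}benzene
Conditions: Et3SiH, CF3CO2H, CH2Cl2, 0 °C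
Reagents that add atoms: none
Why: Ionic hydrogenation as in steps 2 and 4 completes the four-ring chain with its bromine ortho to the terminal benzyloxy group.

Step 7
Reactants: 11 ArT–Br; 12 (3-ethoxy-3-oxopropyl)zinc bromide
Product: 13 ethyl 3-ArT-propanoate
Conditions: 12 (0.5 M in THF), Pd(OAc)2, SPhos, THF, 50 °C
Reagents that add atoms: none
Why: Negishi coupling of a primary alkylzinc bromide, in which the bulky biarylphosphine speeds oxidative addition of the electron-rich ortho-alkoxy aryl bromide to zerovalent palladium and reductive elimination, the ester being inert to the organozinc.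

Step 8
Reactants: 13 ethyl 3-ArT-propanoate
Product: 14 3-ArT-propanoic acid
Conditions: LiOH, THF/MeOH/H2O, rt; then aq HCl
Reagents that add atoms: lithium hydroxide, [Li+].[OH-]
Why: Ordinary saponification of an unhindered ethyl ester, to which benzyl ethers are inert.

Step 9
Reactants: 14 3-ArT-propanoic acid; 15 ethoxyacetylene
Product: 18 3-ethoxy-4-(ArT-methyl)cyclobut-2-en-1-one (racemic), via acid chloride 16 (not isolated), via ketene 17 (not isolated)
Conditions: (COCl)2, DMF (cat.), CH2Cl2, 0 °C → rt, evaporate; then slow addition to 15 (excess), Et3N, Et2O, 0 °C → rt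
Reagents that add atoms: none
Why: Dehydrochlorination gives the monoalkylketene, which undergoes [2+2] cycloaddition with the ynol ether, the nucleophilic CH terminus bonding to the ketene carbonyl carbon so that ethoxy sits at C3 and the arylmethyl group at C4, while slow addition into excess alkyne suppresses ketene dimerisation and the racemic C4 centre is erased in step 12.

Step 10
Reactants: 19 1-(benzyloxy)-2-(bromomethyl)benzene; 20 ethynylmagnesium bromide
Product: 21 1-(benzyloxy)-2-(prop-2-yn-1-yl)benzene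
Conditions: 20 (0.5 M in THF, excess), CuCl (cat.), THF, 50 °C
Reagents that add atoms: none
Why: Copper-catalysed substitution of a benzylic bromide by an alkynyl Grignard reagent, the excess reagent keeping the product as its acetylide and so preventing isomerisation to the allene.

Step 11
Reactants: 21 1-(benzyloxy)-2-(prop-2-yn-1-yl)benzene
Product: 24 ({3-[2-(benzyloxy)phenyl]prop-1-yn-1-yl}oxy)triisopropylsilane, via lithium acetylide 22 (not isolated), via lithium ynolate 23 (not isolated)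
Conditions: n-BuLi, THF, –78 °C; add to LiOOt-Bu (t-BuOOH, LiN(SiMe3)2, THF, –78 °C), –78 → 0 °C; i-Pr3SiOTf, –78 → 0 °C
Reagents that add atoms: tert-butyl hydroperoxide, CC(C)(C)OO; triisopropylsilyl trifluoromethanesulfonate, CC(C)[Si](OS(=O)(=O)C(F)(F)F)(C(C)C)C(C)C
Why: Oxidation of a lithium acetylide by the lithium peroxide (substitution at oxygen with loss of tert-butoxide) gives the ynolate, which the bulky silyl triflate silylates on oxygen to give the siloxyalkyne.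

Step 12
Reactants: 18 3-ethoxy-4-(ArT-methyl)cyclobut-2-en-1-one; 24 ({3-[2-(benzyloxy)phenyl]prop-1-yn-1-yl}oxy)triisopropylsilane
Product: 29 6-[2-(benzyloxy)benzyl]-2-(ArT-methyl)-3-ethoxy-5-(triisopropylsiloxy)phenol, via vinylketene 25 (not isolated), via vinylcyclobutenone 26 (not isolated), via dienylketene 27 (not isolated), via cyclohexadienone 28 (not isolated)
Conditions: 24 (1.5 equiv), toluene, 80 → 110 °C, sealed tube, Ar
Reagents that add atoms: none
Why: Heating opens 18 by conrotatory 4π electrocyclic ring opening to vinylketene 25, the siloxyalkyne adds to its ketene C=C in a [2+2] cycloaddition to give 26, a second 4π opening gives dienylketene 27, and disrotatory 6π electrocyclisation followed by tautomerisation of dienone 28 gives the phenol. The closest known reaction type is the Danheiser benzannulation of cyclobutenones with trialkylsiloxyalkynes to monosilylated resorcinols, applied here to a 3-alkoxy-4-alkylcyclobutenone. Ring A is closed by the thermal 6π electrocyclisation of a dienylketene (C6–C7 bond), after the [2+2] step has made the C7–C8 and C4a–C8a bonds. No stereocentre is created, and the racemic C4 centre of 18 disappears on aromatisation. The step needs regiocontrol only, and this follows from polarity and connectivity: the nucleophilic alkyne carbon bearing the salicyl group bonds to the ketene carbonyl carbon (future C7), the siloxy carbon becomes C8a, and the ethoxy carbon (C5), the unsubstituted carbon (C4a) and the chain-bearing carbon (C6) keep the order fixed in the cyclobutenone. The excess of 24 lets cycloaddition outrun ketene dimerisation and acylation of the product phenol by 25.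

Step 13
Reactants: 29 6-[2-(benzyloxy)benzyl]-2-(ArT-methyl)-3-ethoxy-5-(triisopropylsiloxy)phenol
Product: 30 {3-(benzyloxy)-2-[2-(benzyloxy)benzyl]-4-(ArT-methyl)-5-ethoxyphenoxy}triisopropylsilane
Conditions: NaH, BnBr, Bu4NI (cat.), THF/DMF, 0 °C → rt
Reagents that add atoms: benzyl bromide, BrCc1ccccc1
Why: Williamson etherification of the C7 phenoxide, which is alkylated on oxygen in the dipolar aprotic medium while the aryl triisopropylsilyl ether at C8a survives the anhydrous base.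

Step 14
Reactants: 30 {3-(benzyloxy)-2-[2-(benzyloxy)benzyl]-4-(ArT-methyl)-5-ethoxyphenoxy}triisopropylsilane
Product: 31 3-(benzyloxy)-2-[2-(benzyloxy)benzyl]-4-(ArT-methyl)-5-ethoxyphenol
Conditions: Bu4NF, THF, 0 °C; aq NH4Cl
Reagents that add atoms: none
Why: Fluoride-driven cleavage of the aryl silyl ether frees the C8a phenol alone, since all other oxygens are alkyl ethers.

Step 15
Reactants: 31 3-(benzyloxy)-2-[2-(benzyloxy)benzyl]-4-(ArT-methyl)-5-ethoxyphenol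
Product: 33 1-{4-(benzyloxy)-3-[2-(benzyloxy)benzyl]-5-(ArT-methyl)-6-ethoxy-2-hydroxyphenyl}ethan-1-one, via difluoroboron chelate 32 (not isolated)
Conditions: Ac2O (1.5 equiv), BF3·OEt2, CH2Cl2, 0 °C → rt; then NaOAc, MeOH/H2O, 50 °C
Reagents that add atoms: acetic anhydride, CC(=O)OC(C)=O
Why: BF3-mediated Friedel–Crafts acylation ortho to the free phenol at C4a, the only open carbon of the trioxygenated ring and far more nucleophilic than the monoalkoxy rings, with the ketone held as its difluoroboron chelate until mild hydrolysis and the benzyl aryl ethers tolerating BF3·OEt2 at or below room temperature.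

Step 16
Reactants: 33 1-{4-(benzyloxy)-3-[2-(benzyloxy)benzyl]-5-(ArT-methyl)-6-ethoxy-2-hydroxyphenyl}ethan-1-one
Product: 35 7-(benzyloxy)-8-[2-(benzyloxy)benzyl]-6-(ArT-methyl)-5-ethoxy-4H-chromen-4-one, via enaminone 34 (not isolated)
Conditions: Me2NCH(OMe)2, toluene, 100 °C; then conc. HCl, CH2Cl2, rt
Reagents that add atoms: N,N-dimethylformamide dimethyl acetal, COC(OC)N(C)C
Why: Condensation of the methyl ketone with the amide acetal gives the enaminone, and acid then promotes conjugate addition of the C8a phenol and loss of dimethylamine to close the chromone.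

Step 17
Reactants: 35 7-(benzyloxy)-8-[2-(benzyloxy)benzyl]-6-(ArT-methyl)-5-ethoxy-4H-chromen-4-one; 36 phenylboronic acid
Product: 37 (2S)-7-(benzyloxy)-8-[2-(benzyloxy)benzyl]-6-(ArT-methyl)-5-ethoxy-2-phenylchroman-4-one
Conditions: Pd(OCOCF3)2 (10 mol %), (R)-t-BuPyOx (12 mol %), NH4PF6, H2O, ClCH2CH2Cl, 60 °C
Reagents that add atoms: none
Why: Asymmetric conjugate addition in which a cationic phenyl complex of divalent palladium bearing the chiral pyridine–oxazoline adds across C2=C3 and the enolate is protonated, the (R)-ligand (antipode of the one that gives (R)-configured β-aryl ketones from cyclic enones) being expected to deliver phenyl to the face that makes C2 (S), a centre not touched by base afterwards.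

Step 18
Reactants: 37 (2S)-7-(benzyloxy)-8-[2-(benzyloxy)benzyl]-6-(ArT-methyl)-5-ethoxy-2-phenylchroman-4-one
Product: 38 sarmentosumin C, (2S)-5,7-dihydroxy-8-(2-hydroxybenzyl)-6-{2-hydroxy-5-[2-hydroxy-5-(2-hydroxy-5-(2-hydroxybenzyl)benzyl)benzyl]benzyl}-2-phenylchroman-4-one
Conditions: BCl3 (excess), C6HMe5, CH2Cl2, –78 °C → rt; MeOH
Reagents that add atoms: none
Why: Lewis-acid ether cleavage in which BCl3 removes the six aryl benzyl ethers at low temperature with pentamethylbenzene trapping the benzyl cations, and cleaves the C5 ethyl ether through its chelate with the C4 carbonyl, in a base-free medium that should leave C2 untouched.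

Compound list
1 | 1-(benzyloxy)-2-bromobenzene | Brc1ccccc1OCc1ccccc1 | starting material
2 | 4-(benzyloxy)-3-bromobenzaldehyde | O=Cc1ccc(OCc2ccccc2)c(Br)c1 | starting material
3 | [2-(benzyloxy)phenyl]lithium | [Li]c1ccccc1OCc1ccccc1 | intermediate (not isolated)
4 | [2-(benzyloxy)phenyl][4-(benzyloxy)-3-bromophenyl]methanol (racemic) | OC(c1ccccc1OCc1ccccc1)c1ccc(OCc2ccccc2)c(Br)c1 | intermediate
5 | 1-(benzyloxy)-2-bromo-4-[2-(benzyloxy)benzyl]benzene | Brc1cc(Cc2ccccc2OCc2ccccc2)ccc1OCc1ccccc1 | intermediate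
6 | {2-(benzyloxy)-5-[2-(benzyloxy)benzyl]phenyl}lithium | [Li]c1cc(Cc2ccccc2OCc2ccccc2)ccc1OCc1ccccc1 | intermediate (not isolated)
7 | [4-(benzyloxy)-3-bromophenyl]{2-(benzyloxy)-5-[2-(benzyloxy)benzyl]phenyl}methanol (racemic) | OC(c1cc(Cc2ccccc2OCc2ccccc2)ccc1OCc1ccccc1)c1ccc(OCc2ccccc2)c(Br)c1 | intermediate
8 | 1-(benzyloxy)-4-{2-(benzyloxy)-5-[2-(benzyloxy)benzyl]benzyl}-2-bromobenzene | Brc1cc(Cc2cc(Cc3ccccc3OCc3ccccc3)ccc2OCc2ccccc2)ccc1OCc1ccccc1 | intermediate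
9 | (2-(benzyloxy)-5-{2-(benzyloxy)-5-[2-(benzyloxy)benzyl]benzyl}phenyl)lithium | [Li]c1cc(Cc2cc(Cc3ccccc3OCc3ccccc3)ccc2OCc2ccccc2)ccc1OCc1ccccc1 | intermediate (not isolated)
10 | [4-(benzyloxy)-3-bromophenyl](2-(benzyloxy)-5-{2-(benzyloxy)-5-[2-(benzyloxy)benzyl]benzyl}phenyl)methanol (racemic) | OC(c1cc(Cc2cc(Cc3ccccc3OCc3ccccc3)ccc2OCc2ccccc2)ccc1OCc1ccccc1)c1ccc(OCc2ccccc2)c(Br)c1 | intermediate
11 | ArT–Br, 1-(benzyloxy)-2-bromo-4-{2-(benzyloxy)-5-[2-(benzyloxy)-5-(2-(benzyloxy)benzyl)benzyl]benzyl}benzene | Brc1cc(Cc2cc(Cc3cc(Cc4ccccc4OCc4ccccc4)ccc3OCc3ccccc3)ccc2OCc2ccccc2)ccc1OCc1ccccc1 | intermediate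
12 | (3-ethoxy-3-oxopropyl)zinc bromide | CCOC(=O)CC[Zn]Br | starting material
13 | ethyl 3-ArT-propanoate | CCOC(=O)CCc1cc(Cc2cc(Cc3cc(Cc4ccccc4OCc4ccccc4)ccc3OCc3ccccc3)ccc2OCc2ccccc2)ccc1OCc1ccccc1 | intermediate
14 | 3-ArT-propanoic acid | OC(=O)CCc1cc(Cc2cc(Cc3cc(Cc4ccccc4OCc4ccccc4)ccc3OCc3ccccc3)ccc2OCc2ccccc2)ccc1OCc1ccccc1 | intermediate
15 | ethoxyacetylene | CCOC#C | starting material
16 | 3-ArT-propanoyl chloride | ClC(=O)CCc1cc(Cc2cc(Cc3cc(Cc4ccccc4OCc4ccccc4)ccc3OCc3ccccc3)ccc2OCc2ccccc2)ccc1OCc1ccccc1 | intermediate (not isolated)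
17 | 3-ArT-prop-1-en-1-one (monoalkylketene) | O=C=CCc1cc(Cc2cc(Cc3cc(Cc4ccccc4OCc4ccccc4)ccc3OCc3ccccc3)ccc2OCc2ccccc2)ccc1OCc1ccccc1 | intermediate (not isolated)
18 | 3-ethoxy-4-(ArT-methyl)cyclobut-2-en-1-one (racemic) | CCOC1=CC(=O)C1Cc1cc(Cc2cc(Cc3cc(Cc4ccccc4OCc4ccccc4)ccc3OCc3ccccc3)ccc2OCc2ccccc2)ccc1OCc1ccccc1 | intermediate
19 | 1-(benzyloxy)-2-(bromomethyl)benzene | BrCc1ccccc1OCc1ccccc1 | starting material
20 | ethynylmagnesium bromide | C#C[Mg]Br | starting material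
21 | 1-(benzyloxy)-2-(prop-2-yn-1-yl)benzene | C#CCc1ccccc1OCc1ccccc1 | intermediate
22 | {3-[2-(benzyloxy)phenyl]prop-1-yn-1-yl}lithium | [Li]C#CCc1ccccc1OCc1ccccc1 | intermediate (not isolated)
23 | lithium 3-[2-(benzyloxy)phenyl]prop-1-yn-1-olate | [Li]OC#CCc1ccccc1OCc1ccccc1 | intermediate (not isolated)
24 | ({3-[2-(benzyloxy)phenyl]prop-1-yn-1-yl}oxy)triisopropylsilane | CC(C)[Si](OC#CCc1ccccc1OCc1ccccc1)(C(C)C)C(C)C | intermediate
25 | (3Z)-3-ethoxy-5-ArT-penta-1,3-dien-1-one (vinylketene) | CCO/C(C=C=O)=C\Cc1cc(Cc2cc(Cc3cc(Cc4ccccc4OCc4ccccc4)ccc3OCc3ccccc3)ccc2OCc2ccccc2)ccc1OCc1ccccc1 | intermediate (not isolated)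
26 | 2-[2-(benzyloxy)benzyl]-4-[(Z)-1-ethoxy-3-ArT-prop-1-en-1-yl]-3-(triisopropylsiloxy)cyclobut-2-en-1-one (racemic) | O=C1C(Cc2ccccc2OCc2ccccc2)=C(O[Si](C(C)C)(C(C)C)C(C)C)C1/C(OCC)=C/Cc1cc(Cc2cc(Cc3cc(Cc4ccccc4OCc4ccccc4)ccc3OCc3ccccc3)ccc2OCc2ccccc2)ccc1OCc1ccccc1 | intermediate (not isolated)
27 | (3E,5Z)-2-[2-(benzyloxy)benzyl]-5-ethoxy-7-ArT-3-(triisopropylsiloxy)hepta-1,3,5-trien-1-one (dienylketene) | O=C=C(Cc1ccccc1OCc1ccccc1)/C(O[Si](C(C)C)(C(C)C)C(C)C)=C\C(OCC)=C\Cc1cc(Cc2cc(Cc3cc(Cc4ccccc4OCc4ccccc4)ccc3OCc3ccccc3)ccc2OCc2ccccc2)ccc1OCc1ccccc1 | intermediate (not isolated)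
28 | 2-[2-(benzyloxy)benzyl]-6-(ArT-methyl)-5-ethoxy-3-(triisopropylsiloxy)cyclohexa-2,4-dien-1-one (racemic) | O=C1C(Cc2ccccc2OCc2ccccc2)=C(O[Si](C(C)C)(C(C)C)C(C)C)C=C(OCC)C1Cc1cc(Cc2cc(Cc3cc(Cc4ccccc4OCc4ccccc4)ccc3OCc3ccccc3)ccc2OCc2ccccc2)ccc1OCc1ccccc1 | intermediate (not isolated)
29 | 6-[2-(benzyloxy)benzyl]-2-(ArT-methyl)-3-ethoxy-5-(triisopropylsiloxy)phenol | CCOc1cc(O[Si](C(C)C)(C(C)C)C(C)C)c(Cc2ccccc2OCc2ccccc2)c(O)c1Cc1cc(Cc2cc(Cc3cc(Cc4ccccc4OCc4ccccc4)ccc3OCc3ccccc3)ccc2OCc2ccccc2)ccc1OCc1ccccc1 | intermediate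
30 | {3-(benzyloxy)-2-[2-(benzyloxy)benzyl]-4-(ArT-methyl)-5-ethoxyphenoxy}triisopropylsilane | CCOc1cc(O[Si](C(C)C)(C(C)C)C(C)C)c(Cc2ccccc2OCc2ccccc2)c(OCc2ccccc2)c1Cc1cc(Cc2cc(Cc3cc(Cc4ccccc4OCc4ccccc4)ccc3OCc3ccccc3)ccc2OCc2ccccc2)ccc1OCc1ccccc1 | intermediate
31 | 3-(benzyloxy)-2-[2-(benzyloxy)benzyl]-4-(ArT-methyl)-5-ethoxyphenol | CCOc1cc(O)c(Cc2ccccc2OCc2ccccc2)c(OCc2ccccc2)c1Cc1cc(Cc2cc(Cc3cc(Cc4ccccc4OCc4ccccc4)ccc3OCc3ccccc3)ccc2OCc2ccccc2)ccc1OCc1ccccc1 | intermediate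
32 | difluoroboron chelate of 33 (O,O-chelate of the C8a phenolate and the acetyl oxygen) | CC1=[O+][B-](F)(F)Oc2c(Cc3ccccc3OCc3ccccc3)c(OCc3ccccc3)c(Cc3cc(Cc4cc(Cc5cc(Cc6ccccc6OCc6ccccc6)ccc5OCc5ccccc5)ccc4OCc4ccccc4)ccc3OCc3ccccc3)c(OCC)c12 | intermediate (not isolated)
33 | 1-{4-(benzyloxy)-3-[2-(benzyloxy)benzyl]-5-(ArT-methyl)-6-ethoxy-2-hydroxyphenyl}ethan-1-one | CCOc1c(C(C)=O)c(O)c(Cc2ccccc2OCc2ccccc2)c(OCc2ccccc2)c1Cc1cc(Cc2cc(Cc3cc(Cc4ccccc4OCc4ccccc4)ccc3OCc3ccccc3)ccc2OCc2ccccc2)ccc1OCc1ccccc1 | intermediate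
34 | (E)-1-{4-(benzyloxy)-3-[2-(benzyloxy)benzyl]-5-(ArT-methyl)-6-ethoxy-2-hydroxyphenyl}-3-(dimethylamino)prop-2-en-1-one | CCOc1c(C(=O)/C=C/N(C)C)c(O)c(Cc2ccccc2OCc2ccccc2)c(OCc2ccccc2)c1Cc1cc(Cc2cc(Cc3cc(Cc4ccccc4OCc4ccccc4)ccc3OCc3ccccc3)ccc2OCc2ccccc2)ccc1OCc1ccccc1 | intermediate (not isolated)
35 | 7-(benzyloxy)-8-[2-(benzyloxy)benzyl]-6-(ArT-methyl)-5-ethoxy-4H-chromen-4-one | O=C1C=COc2c(Cc3ccccc3OCc3ccccc3)c(OCc3ccccc3)c(Cc3cc(Cc4cc(Cc5cc(Cc6ccccc6OCc6ccccc6)ccc5OCc5ccccc5)ccc4OCc4ccccc4)ccc3OCc3ccccc3)c(OCC)c12 | intermediate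
36 | phenylboronic acid | OB(O)c1ccccc1 | starting material
37 | (2S)-7-(benzyloxy)-8-[2-(benzyloxy)benzyl]-6-(ArT-methyl)-5-ethoxy-2-phenylchroman-4-one | O=C1C[C@@H](c2ccccc2)Oc2c(Cc3ccccc3OCc3ccccc3)c(OCc3ccccc3)c(Cc3cc(Cc4cc(Cc5cc(Cc6ccccc6OCc6ccccc6)ccc5OCc5ccccc5)ccc4OCc4ccccc4)ccc3OCc3ccccc3)c(OCC)c12 | intermediate
38 | sarmentosumin C, (2S)-5,7-dihydroxy-8-(2-hydroxybenzyl)-6-{2-hydroxy-5-[2-hydroxy-5-(2-hydroxy-5-(2-hydroxybenzyl)benzyl)benzyl]benzyl}-2-phenylchroman-4-one | O=C1C[C@@H](c2ccccc2)Oc2c(Cc3ccccc3O)c(O)c(Cc3cc(Cc4cc(Cc5cc(Cc6ccccc6O)ccc5O)ccc4O)ccc3O)c(O)c21 | target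

Total step count: 18.
Longest linear sequence: 16 steps (steps 1–9, then 12–18).

Steps most likely to fail

1. Step 12. The vinylogous-ester stabilisation of 18 may slow the first 4π ring opening until the siloxyalkyne decomposes, or the vinylketene may be lost to dimerisation and to acylation of the product phenol. Fallback: the same vinylketene is made without heat by 1,4-dehydrochlorination. Setting out from acid 14, activation with carbonyldiimidazole and C-acylation of potassium ethyl malonate (MgCl2, Et3N, MeCN) gives ethyl 3-oxo-5-ArT-pentanoate F1. HC(OEt)3 with a trace of H2SO4 in EtOH converts it into ethyl (E)-3-ethoxy-5-ArT-pent-2-enoate F2. KOH in aqueous EtOH gives (E)-3-ethoxy-5-ArT-pent-2-enoic acid F3, and (COCl)2 gives (E)-3-ethoxy-5-ArT-pent-2-enoyl chloride F4. Slow addition of F4 to Et3N and 24 in toluene at room temperature, then warming to 80 °C, removes a γ-hydrogen and chloride to give vinylketene 25. The route is rejoined at 25 and runs through 26–28 to 29.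

2. Step 17. Carbopalladation of the electron-rich, crowded 5,7-dialkoxychromone may be slow, and the facial selectivity may be poor. Fallback: setting out from acetophenone 33, Claisen–Schmidt condensation with benzaldehyde (KOH, EtOH, rt) gives (E)-1-{4-(benzyloxy)-3-[2-(benzyloxy)benzyl]-5-(ArT-methyl)-6-ethoxy-2-hydroxyphenyl}-3-phenylprop-2-en-1-one F5. NaOAc in refluxing EtOH closes ring C by intramolecular oxa-Michael addition to racemic 7-(benzyloxy)-8-[2-(benzyloxy)benzyl]-6-(ArT-methyl)-5-ethoxy-2-phenylchroman-4-one F6. Preparative HPLC on an amylose tris(3,5-dimethylphenylcarbamate) phase separates the (2S)-enantiomer, which is 37, from (2R)-7-(benzyloxy)-8-[2-(benzyloxy)benzyl]-6-(ArT-methyl)-5-ethoxy-2-phenylchroman-4-one F7. The route is rejoined at 37.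

3. Step 18. Benzyl cations may be captured by the phenolic rings, cleavage of the chelated ethyl ether may stay incomplete, or the Lewis acid may open ring C at O1–C2 with loss of configuration. Fallback: the two kinds of ether are removed by different mechanisms. Setting out from 37, hydrogenolysis (H2, Pd/C, EtOAc/MeOH, rt) removes the six benzyl groups under neutral conditions to give (2S)-5-ethoxy-7-hydroxy-8-(2-hydroxybenzyl)-6-{2-hydroxy-5-[2-hydroxy-5-(2-hydroxy-5-(2-hydroxybenzyl)benzyl)benzyl]benzyl}-2-phenylchroman-4-one F8. Only the chelated ethyl ether then has to be cleaved, with BCl3 and Bu4NI in CH2Cl2 (–78 → 0 °C), and the route is rejoined at 38.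

Further compounds
F1 | step 12 | ethyl 3-oxo-5-ArT-pentanoate | CCOC(=O)CC(=O)CCc1cc(Cc2cc(Cc3cc(Cc4ccccc4OCc4ccccc4)ccc3OCc3ccccc3)ccc2OCc2ccccc2)ccc1OCc1ccccc1
F2 | step 12 | ethyl (E)-3-ethoxy-5-ArT-pent-2-enoate | CCOC(=O)/C=C(/OCC)CCc1cc(Cc2cc(Cc3cc(Cc4ccccc4OCc4ccccc4)ccc3OCc3ccccc3)ccc2OCc2ccccc2)ccc1OCc1ccccc1
F3 | step 12 | (E)-3-ethoxy-5-ArT-pent-2-enoic acid | OC(=O)/C=C(/OCC)CCc1cc(Cc2cc(Cc3cc(Cc4ccccc4OCc4ccccc4)ccc3OCc3ccccc3)ccc2OCc2ccccc2)ccc1OCc1ccccc1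
F4 | step 12 | (E)-3-ethoxy-5-ArT-pent-2-enoyl chloride | ClC(=O)/C=C(/OCC)CCc1cc(Cc2cc(Cc3cc(Cc4ccccc4OCc4ccccc4)ccc3OCc3ccccc3)ccc2OCc2ccccc2)ccc1OCc1ccccc1
F5 | step 17 | (E)-1-{4-(benzyloxy)-3-[2-(benzyloxy)benzyl]-5-(ArT-methyl)-6-ethoxy-2-hydroxyphenyl}-3-phenylprop-2-en-1-one | CCOc1c(C(=O)/C=C/c2ccccc2)c(O)c(Cc2ccccc2OCc2ccccc2)c(OCc2ccccc2)c1Cc1cc(Cc2cc(Cc3cc(Cc4ccccc4OCc4ccccc4)ccc3OCc3ccccc3)ccc2OCc2ccccc2)ccc1OCc1ccccc1
F6 | step 17 | racemic 7-(benzyloxy)-8-[2-(benzyloxy)benzyl]-6-(ArT-methyl)-5-ethoxy-2-phenylchroman-4-one | O=C1CC(c2ccccc2)Oc2c(Cc3ccccc3OCc3ccccc3)c(OCc3ccccc3)c(Cc3cc(Cc4cc(Cc5cc(Cc6ccccc6OCc6ccccc6)ccc5OCc5ccccc5)ccc4OCc4ccccc4)ccc3OCc3ccccc3)c(OCC)c12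
F7 | step 17 | (2R)-7-(benzyloxy)-8-[2-(benzyloxy)benzyl]-6-(ArT-methyl)-5-ethoxy-2-phenylchroman-4-one | O=C1C[C@H](c2ccccc2)Oc2c(Cc3ccccc3OCc3ccccc3)c(OCc3ccccc3)c(Cc3cc(Cc4cc(Cc5cc(Cc6ccccc6OCc6ccccc6)ccc5OCc5ccccc5)ccc4OCc4ccccc4)ccc3OCc3ccccc3)c(OCC)c12
F8 | step 18 | (2S)-5-ethoxy-7-hydroxy-8-(2-hydroxybenzyl)-6-{2-hydroxy-5-[2-hydroxy-5-(2-hydroxy-5-(2-hydroxybenzyl)benzyl)benzyl]benzyl}-2-phenylchroman-4-one | O=C1C[C@@H](c2ccccc2)Oc2c(Cc3ccccc3O)c(O)c(Cc3cc(Cc4cc(Cc5cc(Cc6ccccc6O)ccc5O)ccc4O)ccc3O)c(OCC)c12
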